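The oxolane (ring A) is closed last through its O1–C5 bond. C5 is the benzylic carbon bearing ring B, whose para oxygen carries the side chain. That oxygen lets C5 ionise to a quinone-methide-like cation, the O-alkylated counterpart of the biosynthetic quinone methide, while rings C (on C2) and D (side chain), masked as tosylates, stay inert. In one flask an arylmagnesium reagent carrying the complete threo side chain adds to a 3,4-dimethyl-5-aryl lactol, and acid then cyclises the epimeric open-chain diol stereoconvergently to the 4,5-trans oxolane. The precursors are therefore an acyclic syn,syn stereotriad and an iodoarene.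

Key step: step 11

Remark: oxolane numbering is O1, C2 (bears ring C), C3, C4, C5 (bears ring B); compounds 4, 12, 14 and the (S)-configured phosphoric acid catalyst are assumed to be commercially available.

Step 1
Reactants: 1 vanillin; 2 4-methylbenzenesulfonyl chloride
Product: 3 4-formyl-2-methoxyphenyl 4-methylbenzenesulfonate
Conditions: Et3N, DMAP (cat.), CH2Cl2, 0 °C to rt
Reagents that add atoms: 4-methylbenzenesulfonyl chloride, Cc1ccc(S(=O)(=O)Cl)cc1
Why: O-sulfonylation of the phenol installs a robust, electron-withdrawing tosylate on ring C that later suppresses ionisation at its benzylic carbon; no stereocentre is formed.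

Step 2
Reactants: 3 4-formyl-2-methoxyphenyl 4-methylbenzenesulfonate; 4 (Z)-crotylboronic acid pinacol ester
Product: 5 (1S,2R)-1-[3-methoxy-4-(tosyloxy)phenyl]-2-methylbut-3-en-1-ol
Conditions: (S)-3,3'-bis(2,4,6-triisopropylphenyl)-1,1'-binaphthyl-2,2'-diyl hydrogen phosphate (5 mol %), toluene, −30 °C
Reagents that add atoms: (Z)-crotylboronic acid pinacol ester, C/C=C\CB1OC(C)(C)C(C)(C)O1
Why: Chiral phosphoric acid-catalysed crotylboration through a closed chair (Zimmerman–Traxler) transition state, in which the Z boronate geometry sets the syn OH/CH3 relation and the (S)-catalyst should direct addition to the Si face of the aldehyde to give the (1S,2R) isomer.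

Step 3
Reactants: 5 (1S,2R)-1-[3-methoxy-4-(tosyloxy)phenyl]-2-methylbut-3-en-1-ol; 6 sodium perborate tetrahydrate
Product: 7 (1S,2R)-1-[3-methoxy-4-(tosyloxy)phenyl]-2-methylbutane-1,4-diol
Conditions: 9-borabicyclo[3.3.1]nonane (2.5 equiv), THF, 0 °C to rt; then NaBO3·4H2O, H2O, rt
Reagents that add atoms: sodium perborate, O[B-]1(O)OO[B-](O)(O)OO1.[Na+].[Na+]
Why: Anti-Markovnikov hydroboration–oxidation places boron on the terminal CH2, and the mild perborate oxidation spares the aryl tosylate; no new stereocentre arises.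

Step 4
Reactants: 7 (1S,2R)-1-[3-methoxy-4-(tosyloxy)phenyl]-2-methylbutane-1,4-diol
Product: 8 (4R,5S)-5-[3-methoxy-4-(tosyloxy)phenyl]-4-methyloxolan-2-one
Conditions: TEMPO (0.2 equiv), PhI(OAc)2 (2.5 equiv), CH2Cl2, rt
Reagents that add atoms: none
Why: Oxidative lactonisation: the oxoammonium oxidant takes the primary alcohol to the aldehyde, the benzylic hydroxyl closes to the lactol, and a second oxidation gives the cis-4,5 γ-lactone with both stereocentres untouched.

Step 5
Reactants: 8 (4R,5S)-5-[3-methoxy-4-(tosyloxy)phenyl]-4-methyloxolan-2-one; 9 iodomethane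
Product: 10 (3R,4R,5S)-5-[3-methoxy-4-(tosyloxy)phenyl]-3,4-dimethyloxolan-2-one
Conditions: LiN(SiMe3)2 (1.1 equiv), THF, −78 °C; MeI, −78 to −40 °C
Reagents that add atoms: iodomethane, CI
Why: Lactone enolate alkylation in which iodomethane approaches the face opposite the adjacent C4 methyl (and the cis C5 aryl), setting C3 (R) trans to C4–CH3; the silylamide base is too weak to attack or metalate the tosylate.

Step 6
Reactants: 10 (3R,4R,5S)-5-[3-methoxy-4-(tosyloxy)phenyl]-3,4-dimethyloxolan-2-one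
Product: 11 (3R,4R,5S)-5-[3-methoxy-4-(tosyloxy)phenyl]-3,4-dimethyloxolan-2-ol (anomeric mixture)
Conditions: (i-Bu)2AlH (1.1 equiv), CH2Cl2, −78 °C; aq. potassium sodium tartrate (KNaC4H4O6)
Reagents that add atoms: none
Why: Partial hydride reduction of the lactone stops at the aluminium hemiacetal at low temperature, and the anomeric centre that forms as a mixture is destroyed again in step 11.

Step 7
Reactants: 12 4-iodo-2-methoxyphenol; 2 4-methylbenzenesulfonyl chloride
Product: 13 4-iodo-2-methoxyphenyl 4-methylbenzenesulfonate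
Conditions: Et3N, DMAP (cat.), CH2Cl2, 0 °C to rt
Reagents that add atoms: 4-methylbenzenesulfonyl chloride, Cc1ccc(S(=O)(=O)Cl)cc1
Why: O-sulfonylation of the phenol gives the ring D building block with the same deactivating protecting group as ring C; no stereocentre is formed.

Step 8
Reactants: 12 4-iodo-2-methoxyphenol; 14 (S)-2-hydroxy-N,N-dimethylpropanamide
Product: 15 (R)-2-(4-iodo-2-methoxyphenoxy)-N,N-dimethylpropanamide
Conditions: PPh3, diisopropyl azodicarboxylate, THF, 0 °C to rt
Reagents that add atoms: (S)-2-hydroxy-N,N-dimethylpropanamide, C[C@H](O)C(=O)N(C)C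
Why: Mitsunobu etherification, in which the phenol displaces the activated lactamide oxygen by SN2 with inversion, so the (S) carbinol becomes the (R) aryl ether centre of the side chain.

Step 9
Reactants: 13 4-iodo-2-methoxyphenyl 4-methylbenzenesulfonate; 15 (R)-2-(4-iodo-2-methoxyphenoxy)-N,N-dimethylpropanamide
Product: 17 (R)-2-(4-iodo-2-methoxyphenoxy)-1-[3-methoxy-4-(tosyloxy)phenyl]propan-1-one, via arylmagnesium chloride 16 (not isolated)
Conditions: 13 (1.5 equiv), iPrMgCl·LiCl, THF, −20 °C; then 15, −20 °C to rt; aq. NH4Cl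
Reagents that add atoms: 4-iodo-2-methoxyphenyl 4-methylbenzenesulfonate (aryl donor), COc1cc(I)ccc1OS(=O)(=O)c1ccc(C)cc1
Why: Iodine–magnesium exchange on the activated iodoarene followed by acyl substitution on the tertiary amide, whose chelated tetrahedral magnesium adduct persists until work-up, which prevents over-addition and leaves the α-aryloxy stereocentre intact.

Step 10
Reactants: 17 (R)-2-(4-iodo-2-methoxyphenoxy)-1-[3-methoxy-4-(tosyloxy)phenyl]propan-1-one
Product: 18 (1R,2R)-2-(4-iodo-2-methoxyphenoxy)-1-[3-methoxy-4-(tosyloxy)phenyl]propan-1-ol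
Conditions: LiBH(s-Bu)3, THF, −78 °C; aq. NH4Cl
Reagents that add atoms: none
Why: Non-chelation (polar Felkin–Anh) controlled ketone reduction, in which the bulky hydride attacks anti to the weakly coordinating α-aryloxy group and should give the threo (1R,2R) alcohol.

Step 11
Reactants: 18 (1R,2R)-2-(4-iodo-2-methoxyphenoxy)-1-[3-methoxy-4-(tosyloxy)phenyl]propan-1-ol; 11 (3R,4R,5S)-5-[3-methoxy-4-(tosyloxy)phenyl]-3,4-dimethyloxolan-2-ol
Product: 21 bis-tosylate of the target [(2S,3R,4R,5R)-oxolane with tosylated rings C and D], via bis(chloromagnesium) aryl reagent 19 (not isolated), via epimeric butanediol 20 (not isolated)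
Conditions: 18 (2.2 equiv), iPrMgCl·LiCl (4.4 equiv), THF, −20 °C to rt; then 11, 0 °C to rt; then CF3CO2H (excess), CH2Cl2, 0 °C to rt
Reagents that add atoms: compound 18 (aryl donor), COc1cc([C@@H](O)[C@@H](C)Oc2ccc(I)cc2OC)ccc1OS(=O)(=O)c1ccc(C)cc1
Why: Iodine–magnesium exchange on 18 (after deprotonation of its hydroxyl) gives aryl nucleophile 19, which adds to the open hydroxy-aldehyde form of lactol 11 (Grignard 1,2-addition) to give diol 20 as both C5 epimers; trifluoroacetic acid then ionises only the new carbinol, because ring B carries a para ether oxygen and gives a quinone-methide-like oxocarbenium ion, and the C2 hydroxyl captures it to form the O1–C5 bond. The closest known reaction types are the acid-mediated cyclodehydration of 1,4-diarylbutane-1,4-diols to 2,5-diaryloxolanes and the intramolecular oxa-1,6-addition to a para-quinone methide, which is the ring-closing event of the presumed biosynthesis. Ring A closes in a 5-exo-trig mode onto the cationic C5, whose double bond to ring B lies outside the new ring. The new stereocentre C5 (R) is controlled by the adjacent C4 methyl: in the envelope transition state ring B sits pseudo-equatorial and trans to C4–CH3, and reversible ionisation at C5 lets any cis isomer equilibrate to the trans product, so both diol epimers converge. The step needs chemoselective ionisation at C5 over C2 and over the side-chain carbinol, which the electron-withdrawing tosylates on rings C and D secure, so the kinetically set cis C2/C3 relation and the threo side chain are not scrambled.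

Step 12
Reactants: 21 bis-tosylate of the target
Product: 22 4-[(2S,3R,4R,5R)-5-(4-{[(1R,2R)-1-hydroxy-1-(4-hydroxy-3-methoxyphenyl)propan-2-yl]oxy}-3-methoxyphenyl)-3,4-dimethyloxolan-2-yl]-2-methoxyphenol (target)
Conditions: KOH, MeOH/THF/H2O, 55 °C; then aq. NH4Cl
Reagents that add atoms: none
Why: Saponification of both aryl sulfonates by hydroxide attack at sulfur (S–O cleavage) should release the two phenols, while the benzylic ethers and all six stereocentres are not expected to react under these conditions.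

Compound list
1 | vanillin (4-hydroxy-3-methoxybenzaldehyde) | COc1cc(C=O)ccc1O | starting material
2 | 4-methylbenzenesulfonyl chloride | Cc1ccc(S(=O)(=O)Cl)cc1 | starting material
3 | 4-formyl-2-methoxyphenyl 4-methylbenzenesulfonate | COc1cc(C=O)ccc1OS(=O)(=O)c1ccc(C)cc1 | intermediate
4 | (Z)-crotylboronic acid pinacol ester | C/C=C\CB1OC(C)(C)C(C)(C)O1 | starting material
5 | (1S,2R)-1-[3-methoxy-4-(tosyloxy)phenyl]-2-methylbut-3-en-1-ol | O[C@H](c1ccc(OS(=O)(=O)c2ccc(C)cc2)c(OC)c1)[C@H](C)C=C | intermediate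
6 | sodium perborate tetrahydrate (NaBO3·4H2O, drawn as the anhydrous dimeric peroxoborate) | O[B-]1(O)OO[B-](O)(O)OO1.[Na+].[Na+] | starting material
7 | (1S,2R)-1-[3-methoxy-4-(tosyloxy)phenyl]-2-methylbutane-1,4-diol | O[C@H](c1ccc(OS(=O)(=O)c2ccc(C)cc2)c(OC)c1)[C@H](C)CCO | intermediate
8 | (4R,5S)-5-[3-methoxy-4-(tosyloxy)phenyl]-4-methyloxolan-2-one (4,5-cis) | O1[C@H](c2ccc(OS(=O)(=O)c3ccc(C)cc3)c(OC)c2)[C@H](C)CC1=O | intermediate
9 | iodomethane | CI | starting material
10 | (3R,4R,5S)-5-[3-methoxy-4-(tosyloxy)phenyl]-3,4-dimethyloxolan-2-one (3,4-trans, 4,5-cis) | O1[C@H](c2ccc(OS(=O)(=O)c3ccc(C)cc3)c(OC)c2)[C@H](C)[C@@H](C)C1=O | intermediate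
11 | (3R,4R,5S)-5-[3-methoxy-4-(tosyloxy)phenyl]-3,4-dimethyloxolan-2-ol (anomeric mixture) | O1[C@H](c2ccc(OS(=O)(=O)c3ccc(C)cc3)c(OC)c2)[C@H](C)[C@@H](C)C1O | intermediate
12 | 4-iodo-2-methoxyphenol | COc1cc(I)ccc1O | starting material
13 | 4-iodo-2-methoxyphenyl 4-methylbenzenesulfonate | COc1cc(I)ccc1OS(=O)(=O)c1ccc(C)cc1 | intermediate
14 | (S)-2-hydroxy-N,N-dimethylpropanamide | C[C@H](O)C(=O)N(C)C | starting material
15 | (R)-2-(4-iodo-2-methoxyphenoxy)-N,N-dimethylpropanamide | C[C@@H](Oc1ccc(I)cc1OC)C(=O)N(C)C | intermediate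
16 | [3-methoxy-4-(tosyloxy)phenyl]magnesium chloride (LiCl complex) | COc1cc([Mg]Cl)ccc1OS(=O)(=O)c1ccc(C)cc1 | intermediate
17 | (R)-2-(4-iodo-2-methoxyphenoxy)-1-[3-methoxy-4-(tosyloxy)phenyl]propan-1-one | C[C@@H](Oc1ccc(I)cc1OC)C(=O)c1ccc(OS(=O)(=O)c2ccc(C)cc2)c(OC)c1 | intermediate
18 | (1R,2R)-2-(4-iodo-2-methoxyphenoxy)-1-[3-methoxy-4-(tosyloxy)phenyl]propan-1-ol (threo) | COc1cc([C@@H](O)[C@@H](C)Oc2ccc(I)cc2OC)ccc1OS(=O)(=O)c1ccc(C)cc1 | intermediate
19 | bis(chloromagnesium) aryl reagent from 18 (aryl–MgCl and O–MgCl) | COc1cc([C@@H](O[Mg]Cl)[C@@H](C)Oc2ccc([Mg]Cl)cc2OC)ccc1OS(=O)(=O)c1ccc(C)cc1 | intermediate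
20 | (2R,3R,4S)-2,3-dimethylbutane-1,4-diol bearing ring B with side chain on C1 and ring C on C4 (both C1 epimers) | COc1cc([C@@H](O)[C@@H](C)Oc2ccc(C(O)[C@H](C)[C@@H](C)[C@H](O)c3ccc(OS(=O)(=O)c4ccc(C)cc4)c(OC)c3)cc2OC)ccc1OS(=O)(=O)c1ccc(C)cc1 | intermediate
21 | bis-tosylate of the target, (2S,3R,4R,5R)-oxolane | COc1cc([C@@H](O)[C@@H](C)Oc2ccc([C@@H]3O[C@H](c4ccc(OS(=O)(=O)c5ccc(C)cc5)c(OC)c4)[C@H](C)[C@H]3C)cc2OC)ccc1OS(=O)(=O)c1ccc(C)cc1 | intermediate
22 | 4-[(2S,3R,4R,5R)-5-(4-{[(1R,2R)-1-hydroxy-1-(4-hydroxy-3-methoxyphenyl)propan-2-yl]oxy}-3-methoxyphenyl)-3,4-dimethyloxolan-2-yl]-2-methoxyphenol | COc1cc([C@@H](O)[C@@H](C)Oc2ccc([C@@H]3O[C@H](c4ccc(O)c(OC)c4)[C@H](C)[C@H]3C)cc2OC)ccc1O | target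

Total step count: 12. Longest linear sequence: 8 steps (steps 1–6, 11, 12).

Steps most likely to fail

1. Step 11. The iodine–magnesium exchange on the electron-rich, alkoxide-bearing iodoarene may be incomplete. The organomagnesium may attack a sulfonate. Under acid, Friedel–Crafts capture of the C5 cation by ring C may compete with capture by oxygen. Fallback, setting out from 11 and returning at 21: lactol 11 is treated with (4-benzyloxy-3-methoxyphenyl)magnesium bromide F1 (from 4-benzyloxy-1-bromo-3-methoxybenzene and Mg, THF) and worked up with aq. NH4Cl to give the isolated C1-epimeric diol F2. This is cyclised separately with catalytic p-toluenesulfonic acid in CH2Cl2 at 0 °C to the 4,5-trans oxolane benzyl ether F3. Hydrogenolysis (H2, palladium on carbon, EtOAc) frees the ring B phenol F4. Mitsunobu coupling with 14 gives the oxolane aryloxy amide F5, addition of arylmagnesium 16 gives the oxolane aryloxy ketone F6, and reduction with LiBH(s-Bu)3 as in step 10 returns to 21.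

2. Step 10. Facial selectivity may be poor, because competing lithium chelation between the carbonyl and the aryloxy oxygen favours the erythro alcohol. Fallback, setting out from 17 and returning at 18: the selectivity is deliberately reversed by chelation-controlled reduction with Zn(BH4)2 in Et2O at 0 °C to the erythro (1S,2R) alcohol F7. The carbinol centre is then inverted by a Mitsunobu reaction with 4-nitrobenzoic acid (PPh3, diisopropyl azodicarboxylate) to the (1R,2R) 4-nitrobenzoate F8, and methanolysis (K2CO3, MeOH, 0 °C to rt) gives 18.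

3. Step 9. Acyl substitution on the tertiary amide may be sluggish, and the basic organomagnesium may partly epimerise the α-aryloxy centre. Fallback, setting out from 12 and returning at 17: Mitsunobu coupling of 12 with ethyl (S)-lactate gives ethyl (R)-2-(4-iodo-2-methoxyphenoxy)propanoate F9. Aminolysis with MeONHMe·HCl and AlMe3 in CH2Cl2 gives the N-methoxy-N-methyl amide F10, which reacts cleanly with arylmagnesium 16 at −20 °C to give 17.

Further compounds
F1 | step 11 | (4-benzyloxy-3-methoxyphenyl)magnesium bromide | COc1cc([Mg]Br)ccc1OCc1ccccc1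
F2 | step 11 | (2R,3R,4S)-1-(4-benzyloxy-3-methoxyphenyl)-4-[3-methoxy-4-(tosyloxy)phenyl]-2,3-dimethylbutane-1,4-diol (C1 epimers) | COc1cc(C(O)[C@H](C)[C@@H](C)[C@H](O)c2ccc(OS(=O)(=O)c3ccc(C)cc3)c(OC)c2)ccc1OCc1ccccc1
F3 | step 11 | (2S,3R,4R,5R)-5-(4-benzyloxy-3-methoxyphenyl)-2-[3-methoxy-4-(tosyloxy)phenyl]-3,4-dimethyloxolane | COc1cc([C@@H]2O[C@H](c3ccc(OS(=O)(=O)c4ccc(C)cc4)c(OC)c3)[C@H](C)[C@H]2C)ccc1OCc1ccccc1
F4 | step 11 | 2-methoxy-4-{(2R,3R,4R,5S)-5-[3-methoxy-4-(tosyloxy)phenyl]-3,4-dimethyloxolan-2-yl}phenol | COc1cc([C@@H]2O[C@H](c3ccc(OS(=O)(=O)c4ccc(C)cc4)c(OC)c3)[C@H](C)[C@H]2C)ccc1O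
F5 | step 11 | (R)-2-(aryloxy)-N,N-dimethylpropanamide of phenol F4 | C[C@@H](Oc1ccc([C@@H]2O[C@H](c3ccc(OS(=O)(=O)c4ccc(C)cc4)c(OC)c3)[C@H](C)[C@H]2C)cc1OC)C(=O)N(C)C
F6 | step 11 | (R)-2-(aryloxy)-1-[3-methoxy-4-(tosyloxy)phenyl]propan-1-one of phenol F4 | C[C@@H](Oc1ccc([C@@H]2O[C@H](c3ccc(OS(=O)(=O)c4ccc(C)cc4)c(OC)c3)[C@H](C)[C@H]2C)cc1OC)C(=O)c1ccc(OS(=O)(=O)c2ccc(C)cc2)c(OC)c1
F7 | step 10 | (1S,2R)-2-(4-iodo-2-methoxyphenoxy)-1-[3-methoxy-4-(tosyloxy)phenyl]propan-1-ol (erythro) | COc1cc([C@H](O)[C@@H](C)Oc2ccc(I)cc2OC)ccc1OS(=O)(=O)c1ccc(C)cc1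
F8 | step 10 | (1R,2R)-2-(4-iodo-2-methoxyphenoxy)-1-[3-methoxy-4-(tosyloxy)phenyl]propyl 4-nitrobenzoate | COc1cc([C@@H](OC(=O)c2ccc([N+](=O)[O-])cc2)[C@@H](C)Oc2ccc(I)cc2OC)ccc1OS(=O)(=O)c1ccc(C)cc1
F9 | step 9 | ethyl (R)-2-(4-iodo-2-methoxyphenoxy)propanoate | CCOC(=O)[C@@H](C)Oc1ccc(I)cc1OC
F10 | step 9 | (R)-2-(4-iodo-2-methoxyphenoxy)-N-methoxy-N-methylpropanamide | CON(C)C(=O)[C@@H](C)Oc1ccc(I)cc1OC
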